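Percentage points of the charge are my unit, and I follow one molecule to its fork: I suppose the free catalyst turns starting material into target and other conformer into isomer of the product.

all flasks: starting material 0.50 M; other conformer 0.125 M; added ligand 2.5 mM; impurity 0.78 mM

|  | free catalyst | remark | time |
|---|---|---|---|
| gamma | 3.5 mM | the very flask that is asked about, followed so far |  |
| zeta | 1.8 mM | run made earlier |  |
| flask | 3.5 mM |  | 15 d |

gamma run (percent of the starting material and other conformer together charged)

| time / h | isomer of the product / % | target / % | starting material / % |
|---|---|---|---|
| 2.00 | 29.6 | 28.6 | 24.2 |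
| 6.00 | 40.8 | 42.8 | 10.4 |
| 10.0 | 45.1 | 46.5 | 5.2 |
| 15.0 | 47.0 | 49.7 | 2.4 |
| 20.0 | 48.2 | 49.6 | 1.3 |
| 30.0 | 49.0 | 50.9 | 0 |

zeta run (percent of the starting material and other conformer together charged)

| time / d | isomer of the product / % | target / % | starting material / % |
|---|---|---|---|
| 1.04 | 41.0 | 24.3 | 18.9 |
| 3.00 | 54.5 | 31.7 | 7.9 |
| 5.00 | 60.2 | 34.0 | 3.7 |
| 8.00 | 63.7 | 35.3 | 0.3 |
| 12.0 | 64.0 | 36.5 | 0 |
| 15.0 | 64.0 | 36.8 | 0.2 |

(scatter of a reading: 0.5 percentage points)

- share of isomer of the product in isomer of the product plus target at 6.0 min
- share of isomer of the product in isomer of the product plus target at 15 d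

- what was read earlier has a scatter of 0.5 percentage points, one standard deviation

At the early readings of both runs part of the charge is unread, being neither isomer, target nor starting material. Over the readings from 2.00 h to 10.0 h in gamma, this unread part summed against starting material is 0.673, and from 1.04 d to 5.00 d in zeta it is 0.780. Over those spans, isomer gained per target gained is 0.866 and 1.98.

If the unread part were all other conformer, gamma would give a factor of 1.29, and with the charged ratio of conformer to starting material, 0.250, a share of 24.4 % at 6.0 min. That link is weak: the gain moves between the runs more than the unread part does, so I count as conformer just the difference. This gives 10.4, the selectivity factor, the change in gain over the change in unread part, meaning how many times faster the catalyst turns a molecule of conformer than one of starting material. Each unread part carries the scatter of several readings, so it is rough.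

If the charged ratio still stands at 6.0 min in the flask, an assumption of mine, the odds are 2.60, a share of 72.2 %. Zeta's share goes from 64.3 % at 8.00 d to 63.5 % at 15.0 d, so for 15 d I keep gamma's last share, 49.0 %.

The forecast gives 49.5 % at 6.0 min and 49.1 % at 15 d, holding that “the products appear not to interconvert”.

The flask gives 71.4 % at 6.0 min and 49.4 % at 15 d.

    starting material ⇌ other conformer (K = 0.200, k = 0.280 h⁻¹)
    starting material + free catalyst → free catalyst + target (k = 210 M⁻¹ h⁻¹)
    free catalyst + other conformer → free catalyst + isomer of the product (k = 2200 M⁻¹ h⁻¹)
    free catalyst + added ligand ⇌ idle complex (K = 12000 M⁻¹, k = 220 M⁻¹ h⁻¹)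
    starting material ⇌ dormant form (K = 0.610, k = 6.60 h⁻¹)
    free catalyst + impurity → spent catalyst (k = 93000 M⁻¹ h⁻¹)

In the flask, isomer and target stand level at 0.0922 d. The flask's share at 6.0 min means odds of 2.49, against my 2.60, and over the charged ratio they read a factor of 9.96.

In the neighbour with 0.30 M of starting material, my selectivity factor of 10.4 and that flask's charged ratio give odds of 4.34, a share of 81.3 % at 6.0 min. The computed share there is 80.1 %.

The readings come from a simulation with made-up constants, noise included.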